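The pitfall in this row of flasks is to take a quicker start for a larger end.

| flask | substrate | coupling partner | free catalyst | second catalyst | remark | time |
|---|---|---|---|---|---|---|
| midnight | 0.030 M | 0.022 M | 0.20 mM | 36 µM (in portions, 3) | run made earlier; portions every 15 s |  |
| autumn | 0.020 M | 0.022 M | 0.20 mM | 18 µM (in portions, 3) | run made earlier; portions every 15 s |  |
| teal | 0.020 M | 0.0220 M | 0.20 mM | 36 µM (in portions, 3) | the portions of second catalyst follow each other after 15 s, the first at the start | 12 min |
| red | 0.020 M | 0.0220 M | 0.40 mM | 36 µM (in portions, 3) | the portions of second catalyst follow each other after 15 s, the first at the start | 12 min |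
| green | 0.020 M | 0.0220 M | 0.80 mM | 36 µM (in portions, 3) | the portions of second catalyst follow each other after 15 s, the first at the start | 12 min |
| amber | 0.020 M | 0.0220 M | 1.5 mM | 36 µM (in portions, 3) | the portions of second catalyst follow each other after 15 s, the first at the start | 12 min |

| run | time / min | product / % | substrate / % |
|---|---|---|---|
| midnight | 0.667 | 0.9 | 65.5 |
| midnight | 1.33 | 2.5 | 51.7 |
| midnight | 2.00 | 3.5 | 45.7 |
| midnight | 3.00 | 5.6 | 42.0 |
| midnight | 4.00 | 7.5 | 41.1 |
| autumn | 0.667 | 0 | 65.4 |
| autumn | 1.33 | 1.8 | 51.5 |
| autumn | 2.00 | 2.3 | 46.2 |
| autumn | 3.00 | 3.7 | 43.2 |
| autumn | 4.00 | 5.4 | 41.8 |

(scatter of a reading: 0.3 percentage points)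

1. amount of product at the end, in percent of the substrate charged for teal, red, green, amber, in this order
2. the course of these numbers from the first flask to the last (falls, then rises / hardly changes / falls all the way / rises all the way / rises, then falls)

- for product the crystals are counted in
- as a solid, counted per litre of solution: crystals
- steps that have been proposed: substrate + free catalyst <-> free catalyst + open intermediate; second catalyst + open intermediate <-> catalyst intermediate; coupling partner + catalyst intermediate -> second catalyst + product; substrate + second catalyst -> spent catalyst; coupling partner <-> dormant form; crystals <-> product
- "hardly changes" means that all values lie within two and a half points (for a concentration: within two and a half percent of the largest)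
- no earlier run changes the charge of free catalyst; that part of a forecast is a guess

Free catalyst opens substrate reversibly to open intermediate. Second catalyst takes that up as catalyst intermediate, which coupling partner turns into product, and substrate meanwhile attacks second catalyst to give spent catalyst.

Two chemists read the same runs. In autumn, substrate flattens near 41.8%, and its distances from that level give a relaxation rate of 1.26 min⁻¹, so a filling time of 0.794 min at 0.20 mM of free catalyst. Midnight makes product at 0.600 mM min⁻¹, and autumn, with half the second catalyst, at 0.310 mM min⁻¹. Each second catalyst therefore turns over 16.7 min⁻¹ in midnight and 17.2 min⁻¹ in autumn.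

One chemist concludes that second catalyst holds up later, so the loss that counts falls in the lag, and that more free catalyst, by shortening the lag, should raise the yield in every flask. The other answers that free catalyst stands on both sides of the opening step, a pre-equilibrium in the usual term, so it changes how fast the balance comes and not where it lies.

My reckoning follows the other chemist. Taking the filling rate in proportion to free catalyst, which is a guess because no earlier run varies that charge, amber fills in 0.106 min. Teal's filling time is already short beside the 12 min allowed. Amber therefore runs ahead of teal by 0.688 min. This head start is the filling time saved by the extra free catalyst. As a rough price, I take the rate from midnight's first minutes, a run with teal's charge of second catalyst but more substrate; at that rate the head start is worth 2.1 percentage points of the substrate charged, which lies inside the margin for a row that hardly changes.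

The other side's numbers are the forecast, 26%, 30%, 34% and 37%, shape rises all the way, a gain of 11 points where mine has 2.1 points, on the ground that “Yield should therefore rise, with diminishing returns.”

The simulation gives 19.0%, 20.4%, 21.0% and 21.2%, shape hardly changes.

    substrate + free catalyst ⇌ free catalyst + open intermediate (K = 1.30, k = 4000 M⁻¹ min⁻¹)
    second catalyst + open intermediate ⇌ catalyst intermediate (K = 110 M⁻¹, k = 81000 M⁻¹ min⁻¹)
    coupling partner + catalyst intermediate → second catalyst + product (k = 2000 M⁻¹ min⁻¹)
    substrate + second catalyst → spent catalyst (k = 16.0 M⁻¹ min⁻¹)
    coupling partner ⇌ dormant form (K = 0.980, k = 0.100 min⁻¹)
    crystals ⇌ product, rate k6*(cs6 - [product]) while solid is left; crystals form when [product] > cs6 (solubility = 6.50 mM, k = 38.0 min⁻¹)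

At teal's own average pace of 0.317 mM min⁻¹, the head start is worth 1.1 points of the 2.2 points the flask gains from teal to amber, and green's head start of 0.595 min is worth 0.94 points of its 2 points. Midnight's early rate is faster than that pace, so the nearness of 2.1 points to the flask's gain is no check. The first chemist's sparing shows at 12.0 min: spent catalyst stands at 50.4% of the second catalyst charged in amber and 54.7% in teal. The level of the row is another matter: taking away the return of catalyst intermediate to second catalyst and open intermediate, the largest single effect on teal, lifts teal from 19.0% to 43.5%.

The runs were computed with made-up constants, and the scatter is random.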